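The route rests on cutting the bond between the ring nitrogen and C6 of the piperidine. The key step exploits the 1,5 spacing of the nitrogen on C2 and the carbon C6. It also exploits the cis C2 methyl and C3 oxygen, which shield one face of the C6=N bond. One hydrogenation of an acyclic azido hydroxy ynone reduces azide and alkyne, closes the ring as a cyclic imine and sets C6. That precursor joins an azido lactone from L-rhamnal (C3 is sugar C4, retained; C2 is sugar C5, inverted by azide) with a ketal-masked C14 lithium acetylide. Ketal hydrolysis and acidic O-acetylation finish.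

Key step: step 10

Remark on the chemistry: the γ-hydroxy ketones of this route are drawn open-chain. Their five-membered lactol tautomers are the same material and feed the same reactions. The keto ester from the acetoacetate alkylation is racemic at a centre that the next step destroys.

Step 1
Reactants: 1 3,4-di-O-acetyl-L-rhamnal [(2S,3S,4S)-2-methyl-3,4-dihydro-2H-pyran-3,4-diyl diacetate]
Product: 3 (5R,6S)-5-acetoxy-6-methyl-5,6-dihydro-2H-pyran-2-one, via anomeric perester 2 (not isolated)
Conditions: dried mCPBA (1.3 equiv), BF3·OEt2 (0.5 equiv), CH2Cl2, −20 to 0 °C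
Reagents that add atoms: 3-chloroperoxybenzoic acid (mCPBA), O=C(OO)c1cccc(Cl)c1
Why: BF3-induced peroxidation of a glycal ester, in which Ferrier-type ionisation of the allylic C3 acetate, capture of the allyl oxocarbenium ion at C1 by the peracid and fragmentation of perester 2 (the anomeric hydrogen and 3-chlorobenzoate leave) should give the enelactone without chromium, while sugar C4 and C5 are spectators.

Step 2
Reactants: 3 (5R,6S)-5-acetoxy-6-methyl-5,6-dihydro-2H-pyran-2-one
Product: 4 4-O-acetyl-2,3,6-trideoxy-L-erythro-hexono-1,5-lactone [(5R,6S)-5-acetoxy-6-methyloxan-2-one]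
Conditions: H2 (1 atm), 10% Pd/C, EtOAc, rt
Reagents that add atoms: none
Why: Heterogeneous catalytic hydrogenation of the conjugated C2=C3 bond is fast at low pressure in a neutral aprotic solvent, which keeps hydrogenolysis of the allylic acetate in check, and no stereocentre is made or touched.

Step 3
Reactants: 4 4-O-acetyl-2,3,6-trideoxy-L-erythro-hexono-1,5-lactone
Product: 6 (4R,5S)-5-hydroxyhexan-4-olide [(5R)-5-[(1S)-1-hydroxyethyl]oxolan-2-one], via diol methyl ester 5 (not isolated)
Conditions: K2CO3 (0.2 equiv), MeOH, 0 °C to rt; then Amberlyst 15 (H+ form), rt; filter, evaporate from toluene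
Reagents that add atoms: none
Why: Zemplén-type transesterification strips the acetate and opens the δ-lactone to diol ester 5, and acid-catalysed relactonisation then chooses the thermodynamically favoured five-membered ring through O4, so that only the C5 hydroxyl stays free and no C–O bond at a stereocentre is broken.

Step 4
Reactants: 6 (4R,5S)-5-hydroxyhexan-4-olide
Product: 7 (4R,5R)-5-azidohexan-4-olide [(5R)-5-[(1R)-1-azidoethyl]oxolan-2-one]
Conditions: PPh3, DIAD, DPPA (1.5 equiv each), THF, 0 °C to rt; chromatography, no distillation
Reagents that add atoms: diphenylphosphoryl azide (DPPA), [N-]=[N+]=NP(=O)(Oc1ccccc1)Oc1ccccc1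
Why: Mitsunobu reaction with azide as the nucleophile, in which the unhindered methyl carbinol is activated as its oxyphosphonium salt and displaced by SN2, which inverts sugar C5 from S to R, while C4 is tied up in the lactone and cannot take part.

Step 5
Reactants: 8 undec-10-yn-1-ol
Product: 9 11-bromoundec-1-yne
Conditions: CBr4, PPh3, CH2Cl2, 0 °C
Reagents that add atoms: carbon tetrabromide, BrC(Br)(Br)Br
Why: Appel reaction, an SN2 bromination of a primary alcohol under neutral conditions that leave the terminal alkyne alone.

Step 6
Reactants: 9 11-bromoundec-1-yne; 10 ethyl acetoacetate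
Product: 12 ethyl 2-acetyltridec-12-ynoate (racemic), via sodium enolate 11 (not isolated)
Conditions: NaOEt (1.1 equiv), NaI (0.1 equiv), EtOH, reflux
Reagents that add atoms: none
Why: Acetoacetic ester synthesis, in which ethoxide deprotonates only the 1,3-dicarbonyl compound (the alkyne C–H is far less acidic) and enolate 11 C-alkylates the primary bromide by SN2 with iodide catalysis.

Step 7
Reactants: 12 ethyl 2-acetyltridec-12-ynoate
Product: 14 tetradec-13-yn-2-one, via β-keto acid 13 (not isolated)
Conditions: NaOH (1.5 equiv, 5% aq), EtOH, rt; then aq HCl to pH 1, 60 °C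
Reagents that add atoms: none
Why: Ketonic cleavage of a β-keto ester, in which dilute hydroxide saponifies without retro-Claisen cleavage and β-keto acid 13 loses CO2 through the usual cyclic transition state on warming in acid, conditions that do not hydrate a terminal alkyne.

Step 8
Reactants: 14 tetradec-13-yn-2-one
Product: 15 2-(dodec-11-yn-1-yl)-2-methyl-1,3-dioxolane
Conditions: HOCH2CH2OH (3 equiv), TsOH·H2O (0.05 equiv), toluene, Dean–Stark, reflux
Reagents that add atoms: ethylene glycol, OCCO
Why: Acid-catalysed ketalisation driven by azeotropic removal of water, and the dioxolane is needed to withstand n-BuLi in step 9 and to keep this ketone out of the reductive amination in step 10.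

Step 9
Reactants: 7 (4R,5R)-5-azidohexan-4-olide; 15 2-(dodec-11-yn-1-yl)-2-methyl-1,3-dioxolane
Product: 17 (2R,3R)-2-azido-3-hydroxy-18-(2-methyl-1,3-dioxolan-2-yl)octadec-7-yn-6-one, via lithium acetylide 16 (not isolated)
Conditions: 15 (1.2 equiv), n-BuLi (1.15 equiv), THF, −78 °C; 7 in THF, −78 °C; AcOH in THF, −78 °C; cold aq NaHCO3 work-up, short silica pad, bath below 25 °C, used the same day
Reagents that add atoms: none
Why: Addition of a lithium acetylide to a γ-lactone (acyl substitution with ring opening), in which the tetrahedral lithium hemiketal persists at −78 °C so that the ynone is released only on quenching and a second addition is avoided, the slight deficit of n-BuLi leaves no alkyllithium to attack the azide, and neither stereocentre is involved.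

Step 10
Reactants: 17 (2R,3R)-2-azido-3-hydroxy-18-(2-methyl-1,3-dioxolan-2-yl)octadec-7-yn-6-one
Product: 20 (2R,3R,6S)-2-methyl-6-[12-(2-methyl-1,3-dioxolan-2-yl)dodecyl]piperidin-3-ol (spectaline ethylene ketal), via amino hydroxy ketone 18 (not isolated), via cyclic imine 19 (not isolated)
Conditions: H2 (1–3 atm), 10% Pd/C, MeOH, rt; 17 added slowly as a dilute solution to the prereduced catalyst
Reagents that add atoms: none
Why: On Pd/C the azide of 17 loses dinitrogen to give the primary amine and the ynone takes up two equivalents of hydrogen, so amino ketone 18 arises; its nitrogen adds to the C6 carbonyl, water is lost to give tetrahydropyridine 19, and the C=N bond is hydrogenated in the same flask. The closest known reaction type is the one-pot hydrogenolytic unmasking of an azide or N-Cbz group followed by intramolecular reductive amination of the 1,5-amino ketone, a standard entry to cis-2,6-dialkylpiperidin-3-ols. The piperidine, the only ring formed, closes in a 6-exo-trig mode, since nitrogen attacks the carbonyl carbon and the carbonyl oxygen stays outside the new ring. C6 is the only new stereocentre and is under substrate control: 19 meets the metal surface with the face that carries the C2 and C3 hydrogens, away from the cis methyl and hydroxyl groups, so hydrogen enters there and the chain ends up on the methyl and hydroxyl side, which is 6S with both alkyl groups equatorial and the hydroxyl axial. The step needs facial selectivity at C=N, secured by those two cis substituents, and preference for intramolecular over intermolecular capture of the amine, secured by the 1,5 spacing, by dilution with slow addition and by the fast saturation of the alkyne. The dioxolane keeps the remote ketone out of the reductive amination and is safe because the medium is neutral to basic.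

Step 11
Reactants: 20 spectaline ethylene ketal
Product: 21 (−)-spectaline [14-[(2S,5R,6R)-5-hydroxy-6-methylpiperidin-2-yl]tetradecan-2-one]
Conditions: 2 M aq HCl, THF, rt; then aq NaOH to pH 11, CH2Cl2 extraction
Reagents that add atoms: water, O
Why: Acid-catalysed ketal hydrolysis, during which the protonated piperidine is inert and nothing can epimerise because none of the three stereocentres lies next to a carbonyl group.

Step 12
Reactants: 21 (−)-spectaline
Product: 22 (−)-3-O-acetylspectaline [(2R,3R,6S)-2-methyl-6-(13-oxotetradecyl)piperidin-3-yl acetate]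
Conditions: AcCl (5 equiv), CF3CO2H, 0 °C to rt; evaporate; cold sat. aq NaHCO3, CH2Cl2
Reagents that add atoms: acetyl chloride, CC(=O)Cl
Why: Chemoselective O-acylation of an amino alcohol in strong acid, in which the nitrogen is fully protonated and so not nucleophilic while the axial C3 hydroxyl is acetylated with retention, and a brief cold bicarbonate work-up frees the base before O-to-N acetyl migration, which would need a strained bridged intermediate, can set in.

Compound list
1 | 3,4-di-O-acetyl-L-rhamnal | C[C@@H]1OC=C[C@H](OC(C)=O)[C@H]1OC(C)=O | starting material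
2 | 4-O-acetyl-2,3,6-trideoxy-L-erythro-hex-2-enopyranosyl 3-chloroperoxybenzoate (anomeric mixture) | C[C@@H]1OC(OOC(=O)c2cccc(Cl)c2)C=C[C@H]1OC(C)=O | intermediate
3 | (5R,6S)-5-acetoxy-6-methyl-5,6-dihydro-2H-pyran-2-one | C[C@@H]1OC(=O)C=C[C@H]1OC(C)=O | intermediate
4 | 4-O-acetyl-2,3,6-trideoxy-L-erythro-hexono-1,5-lactone | C[C@@H]1OC(=O)CC[C@H]1OC(C)=O | intermediate
5 | methyl (4R,5S)-4,5-dihydroxyhexanoate | C[C@H](O)[C@H](O)CCC(=O)OC | intermediate
6 | (4R,5S)-5-hydroxyhexan-4-olide | C[C@H](O)[C@H]1CCC(=O)O1 | intermediate
7 | (4R,5R)-5-azidohexan-4-olide | C[C@@H](N=[N+]=[N-])[C@H]1CCC(=O)O1 | intermediate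
8 | undec-10-yn-1-ol | C#CCCCCCCCCCO | starting material
9 | 11-bromoundec-1-yne | C#CCCCCCCCCCBr | intermediate
10 | ethyl acetoacetate | CCOC(=O)CC(C)=O | starting material
11 | sodium enolate of ethyl acetoacetate | [Na+].CCOC(=O)C=C(C)[O-] | intermediate
12 | ethyl 2-acetyltridec-12-ynoate (racemic) | CCOC(=O)C(CCCCCCCCCC#C)C(C)=O | intermediate
13 | 2-acetyltridec-12-ynoic acid (racemic) | OC(=O)C(CCCCCCCCCC#C)C(C)=O | intermediate
14 | tetradec-13-yn-2-one | CC(=O)CCCCCCCCCCC#C | intermediate
15 | 2-(dodec-11-yn-1-yl)-2-methyl-1,3-dioxolane | CC1(CCCCCCCCCCC#C)OCCO1 | intermediate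
16 | lithium 12-(2-methyl-1,3-dioxolan-2-yl)dodec-1-yn-1-ide | [Li]C#CCCCCCCCCCCC1(C)OCCO1 | intermediate
17 | (2R,3R)-2-azido-3-hydroxy-18-(2-methyl-1,3-dioxolan-2-yl)octadec-7-yn-6-one | C[C@@H](N=[N+]=[N-])[C@H](O)CCC(=O)C#CCCCCCCCCCCC1(C)OCCO1 | intermediate
18 | (2R,3R)-2-amino-3-hydroxy-18-(2-methyl-1,3-dioxolan-2-yl)octadecan-6-one | C[C@@H](N)[C@H](O)CCC(=O)CCCCCCCCCCCCC1(C)OCCO1 | intermediate
19 | (2R,3R)-2-methyl-6-[12-(2-methyl-1,3-dioxolan-2-yl)dodecyl]-2,3,4,5-tetrahydropyridin-3-ol | C[C@H]1N=C(CCCCCCCCCCCCC2(C)OCCO2)CC[C@H]1O | intermediate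
20 | (2R,3R,6S)-2-methyl-6-[12-(2-methyl-1,3-dioxolan-2-yl)dodecyl]piperidin-3-ol | CC1(CCCCCCCCCCCC[C@H]2CC[C@@H](O)[C@@H](C)N2)OCCO1 | intermediate
21 | (−)-spectaline | CC(=O)CCCCCCCCCCCC[C@H]1CC[C@@H](O)[C@@H](C)N1 | intermediate
22 | (−)-3-O-acetylspectaline | CC(=O)CCCCCCCCCCCC[C@H]1CC[C@@H](OC(C)=O)[C@@H](C)N1 | target

Total step count: 12. Longest linear sequence: 8 steps (steps 1–4 then 9–12; the branch through steps 5–8 then 9–12 is equally long).

Steps most likely to fail

1. Step 9.
- What may go wrong: the acetylide may deprotonate the lactone instead of adding to it. The organolithium may attack the azide. The azido ynone may also be lost by intramolecular azide–alkyne cycloaddition during work-up.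
- The fallback removes the azide before the C–C bond is made and sets out from 7. Hydrogenation (H2, 10% Pd/C, MeOH) should give the amine, which opens the γ-lactone by O-to-N acyl transfer to the lactam (5R,6R)-5-hydroxy-6-methylpiperidin-2-one F1.
- Silylation (TBSCl, imidazole, DMF) gives (5R,6R)-5-(tert-butyldimethylsilyloxy)-6-methylpiperidin-2-one F2. N-acylation (n-BuLi, then CbzCl, THF, −78 °C) gives benzyl (2R,3R)-3-(tert-butyldimethylsilyloxy)-2-methyl-6-oxopiperidine-1-carboxylate F3.
- Acetylide 16 opens the activated ring carbonyl at −78 °C to the acyclic ynone benzyl N-[(2R,3R)-3-(tert-butyldimethylsilyloxy)-18-(2-methyl-1,3-dioxolan-2-yl)-6-oxooctadec-7-yn-2-yl]carbamate F4, which holds no azide and can be stored.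
- One hydrogenation (H2, Pd/C, MeOH) cleaves the Cbz group, saturates the alkyne and runs the same ring closure and imine reduction. It gives (2R,3R,6S)-3-(tert-butyldimethylsilyloxy)-2-methyl-6-[12-(2-methyl-1,3-dioxolan-2-yl)dodecyl]piperidine F5.
- Aqueous HCl as in step 11 removes silyl ether and ketal together, and the route is rejoined at 21.

2. Step 10.
- What may go wrong: the freed amine may add intermolecularly to ynone that is not yet reduced. The amine may poison the catalyst so that the sequence stalls at the imine. Facial selectivity on the metal surface may be poor.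
- The fallback separates ring closure from reduction and sets out from 17. PPh3 in dry THF at rt turns the azide into the iminophosphorane (Staudinger reaction). This closes onto the C6 ketone by intramolecular aza-Wittig reaction to (2R,3R)-2-methyl-6-[12-(2-methyl-1,3-dioxolan-2-yl)dodec-1-yn-1-yl]-2,3,4,5-tetrahydropyridin-3-ol F6, so that no free amine ever meets an ynone.
- NaBH4 in MeOH at −20 °C then delivers hydride axially, anti to the C2 methyl. This stereoelectronic control is independent of a catalyst surface and gives (2R,3R,6R)-2-methyl-6-[12-(2-methyl-1,3-dioxolan-2-yl)dodec-1-yn-1-yl]piperidin-3-ol F7. The spatial arrangement is the same all-cis one; the descriptor changes only through the priority of the alkynyl group.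
- Hydrogenation of the alkyne (H2, Pd/C, EtOAc) brings the material back to the route at 20.

3. Step 4.
- What may go wrong: displacement at the oxygen-flanked secondary centre may be slow. Elimination may compete, and separation of the small polar azide from the phosphine oxide and hydrazide residues may be tedious.
- The fallback splits activation and displacement and sets out from 6. MsCl and Et3N in CH2Cl2 at 0 °C give the isolable sulfonate (1S)-1-[(2R)-5-oxooxolan-2-yl]ethyl methanesulfonate F8. NaN3 in DMF at 70 °C displaces it by SN2 with inversion, and the route is rejoined at 7.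

Further compounds
F1 | step 9 | (5R,6R)-5-hydroxy-6-methylpiperidin-2-one | O=C1CC[C@@H](O)[C@@H](C)N1
F2 | step 9 | (5R,6R)-5-(tert-butyldimethylsilyloxy)-6-methylpiperidin-2-one | O=C1CC[C@@H](O[Si](C)(C)C(C)(C)C)[C@@H](C)N1
F3 | step 9 | benzyl (2R,3R)-3-(tert-butyldimethylsilyloxy)-2-methyl-6-oxopiperidine-1-carboxylate | O=C1CC[C@@H](O[Si](C)(C)C(C)(C)C)[C@@H](C)N1C(=O)OCc2ccccc2
F4 | step 9 | benzyl N-[(2R,3R)-3-(tert-butyldimethylsilyloxy)-18-(2-methyl-1,3-dioxolan-2-yl)-6-oxooctadec-7-yn-2-yl]carbamate | C[C@@H](NC(=O)OCc1ccccc1)[C@H](O[Si](C)(C)C(C)(C)C)CCC(=O)C#CCCCCCCCCCCC2(C)OCCO2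
F5 | step 9 | (2R,3R,6S)-3-(tert-butyldimethylsilyloxy)-2-methyl-6-[12-(2-methyl-1,3-dioxolan-2-yl)dodecyl]piperidine | CC1(CCCCCCCCCCCC[C@H]2CC[C@@H](O[Si](C)(C)C(C)(C)C)[C@@H](C)N2)OCCO1
F6 | step 10 | (2R,3R)-2-methyl-6-[12-(2-methyl-1,3-dioxolan-2-yl)dodec-1-yn-1-yl]-2,3,4,5-tetrahydropyridin-3-ol | C[C@H]1N=C(C#CCCCCCCCCCCC2(C)OCCO2)CC[C@H]1O
F7 | step 10 | (2R,3R,6R)-2-methyl-6-[12-(2-methyl-1,3-dioxolan-2-yl)dodec-1-yn-1-yl]piperidin-3-ol | CC1(CCCCCCCCCCC#C[C@H]2CC[C@@H](O)[C@@H](C)N2)OCCO1
F8 | step 4 | (1S)-1-[(2R)-5-oxooxolan-2-yl]ethyl methanesulfonate | C[C@H](OS(C)(=O)=O)[C@H]1CCC(=O)O1
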